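## Retrosynthetic overview

1. The target is the 20-membered dilactone of two 9-hydroxy-10-(oxazol-5-yl)deca-2,4-dienoic acids, one of them 2-methylated. Both (Z,Z)-dienes are unveiled in the last step by cis-semi-reduction of (Z)-enynes (C4≡C5 and C4′≡C5′).
2. Key disconnection: the C6–C7 CH2–CH2 bond of the 2-methyl half, closed by a nickel-catalysed reductive union of two electrophilic carbons. The enabling feature is that C6 is the sp3 carbon flanking C5 of the C4≡C5 alkyne (a primary propargylic position in the future 20-membered ring), while C7 is an unhindered primary CH2 beside the C8 methyl stereocentre.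
3. The seco-diester comes from a Sonogashira union (C3′–C4′) of an alkyne ester with a (Z)-iodoacrylate ester, a Yamaguchi esterification (O9′–C1) and an intermolecular Negishi propargyl–alkyl coupling (C6′–C7′).
4. All four stereocentres stem from (R)-4-silyloxycyclopent-2-enone: anti cuprate addition sets C8, ozonolytic cleavage of a ring C–C bond gives a δ-lactone, and a Schöllkopf reaction turns the lactone into the 5-substituted oxazole.
5. Ring order: δ-lactone (step 2, temporary), oxazole rings (step 3), 20-membered macrocycle (step 17).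

Key step: step 17

Locants: C1–C10 belong to the 2-methyl hydroxy-acid half (C1 ester carbonyl, C9 carbinol carbon, C10 the CH2 on the oxazole, C11 the oxazole carbon bonded to C10); primed locants belong to the other half.

Assumption: methyl isocyanide is taken as a purchasable reagent (it is otherwise made by dehydration of N-methylformamide).

## Route

Step 1
Reactants: 1 (4R)-4-[(tert-butyldimethylsilyl)oxy]cyclopent-2-en-1-one
Product: 2 tert-butyldimethyl{[(1R,2R)-2-methyl-4-[(trimethylsilyl)oxy]cyclopent-3-en-1-yl]oxy}silane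
Conditions: Me2CuLi, Me3SiCl, Et3N, THF, −78 °C
Reagents that add atoms: lithium dimethylcuprate, [Li+].C[Cu-]C; chlorotrimethylsilane, C[Si](C)(C)Cl
Why: Gilman cuprate 1,4-addition takes place anti to the C9 silyloxy group, so the C8 methyl stereocentre is set trans to it by 1,2-substrate control, and silylation fixes the enolate regiospecifically between C11 and C7 before it can equilibrate and expel silyloxide.

Step 2
Reactants: 2 tert-butyldimethyl{[(1R,2R)-2-methyl-4-[(trimethylsilyl)oxy]cyclopent-3-en-1-yl]oxy}silane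
Product: 4 (4R,5R)-4-[(tert-butyldimethylsilyl)oxy]-5-methyloxan-2-one, via hydroxy acid 3 (not isolated)
Conditions: O3, CH2Cl2/MeOH, −78 °C; NaBH4, −78 to 0 °C; 1 M HCl to pH 3; PPTS (cat.), CH2Cl2, 25 °C
Reagents that add atoms: ozone, [O-][O+]=O
Why: Ozonolysis of the silyl enol ether (Criegee cleavage) cuts only the C7=C11 bond of the five-membered ring, borohydride reduces the C7 terminus to the primary alcohol while C11 emerges as the acid, and acid-catalysed δ-lactonisation should give 4 with both stereocentres untouched.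

Step 3
Reactants: 4 (4R,5R)-4-[(tert-butyldimethylsilyl)oxy]-5-methyloxan-2-one; 5 methyl isocyanide
Product: 8 (2R,3R)-3-[(tert-butyldimethylsilyl)oxy]-2-methyl-4-(1,3-oxazol-5-yl)butan-1-ol, via lithiomethyl isocyanide 6 (not isolated), via isocyano ketone 7 (not isolated)
Conditions: 5, n-BuLi, THF, −78 °C; then 4, −78 to 0 °C; AcOH
Reagents that add atoms: none
Why: Schöllkopf oxazole synthesis, in which C-acylation of lithiomethyl isocyanide by the lactone opens the ring to the α-isocyano ketone enolate, which closes through oxygen onto the isocyanide carbon and aromatises on protonation to the 5-substituted oxazole while releasing the C7 hydroxyl; no stereocentre takes part.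

Step 4
Reactants: 8 (2R,3R)-3-[(tert-butyldimethylsilyl)oxy]-2-methyl-4-(1,3-oxazol-5-yl)butan-1-ol
Product: 9 5-{(2R,3S)-2-[(tert-butyldimethylsilyl)oxy]-4-iodo-3-methylbutyl}-1,3-oxazole
Conditions: I2, PPh3, imidazole, CH2Cl2, 0 °C
Reagents that add atoms: iodine, II
Why: Appel-type iodination (Garegg–Samuelsson conditions) of the unhindered primary alcohol by SN2 displacement of the alkoxyphosphonium group; the silyl ether and the oxazole are inert.

Step 5
Reactants: 9 5-{(2R,3S)-2-[(tert-butyldimethylsilyl)oxy]-4-iodo-3-methylbutyl}-1,3-oxazole; 10 3-bromo-1-(trimethylsilyl)prop-1-yne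
Product: 12 5-{(2R,3R)-2-[(tert-butyldimethylsilyl)oxy]-3-methyl-7-(trimethylsilyl)hept-6-yn-1-yl}-1,3-oxazole, via alkylzinc iodide 11 (not isolated)
Conditions: Zn dust, LiCl, THF, 40 °C; then 10, NiCl2·glyme (10 mol%), 2,2′:6′,2″-terpyridine (10 mol%), DMA, 25 °C
Reagents that add atoms: none
Why: LiCl-promoted zinc insertion into the primary iodide followed by a nickel/terpyridine Negishi alkyl–propargyl cross-coupling, which bonds at the propargylic CH2 (the silyl group on the alkyne disfavours the allenyl terminus) and forms C6′–C7′ without touching C8′ or C9′.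

Step 6
Reactants: 12 5-{(2R,3R)-2-[(tert-butyldimethylsilyl)oxy]-3-methyl-7-(trimethylsilyl)hept-6-yn-1-yl}-1,3-oxazole
Product: 13 (2R,3R)-3-methyl-1-(1,3-oxazol-5-yl)hept-6-yn-2-ol
Conditions: Bu4NF, THF, 0 to 25 °C
Reagents that add atoms: none
Why: Fluoride-mediated desilylation should remove the alkynyl C–Si and the secondary O–Si groups in one operation.

Step 7
Reactants: 14 4-[(tert-butyldimethylsilyl)oxy]but-2-yn-1-ol
Product: 15 4-[(tert-butyldimethylsilyl)oxy]but-2-ynal
Conditions: MnO2, CH2Cl2, 25 °C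
Reagents that add atoms: none
Why: MnO2 oxidation is selective for the propargylic alcohol and stops at the ynal.

Step 8
Reactants: 15 4-[(tert-butyldimethylsilyl)oxy]but-2-ynal; 16 ethyl 2-[bis(2,2,2-trifluoroethoxy)phosphoryl]propanoate
Product: 17 ethyl (2Z)-6-[(tert-butyldimethylsilyl)oxy]-2-methylhex-2-en-4-ynoate
Conditions: KN(SiMe3)2, 18-crown-6, THF, −78 °C
Reagents that add atoms: none
Why: Still–Gennari variant of the Horner–Wadsworth–Emmons olefination, whose electron-poor phosphonate under dissociating conditions should give the kinetic (Z)-trisubstituted C2=C3 enoate.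

Step 9
Reactants: 17 ethyl (2Z)-6-[(tert-butyldimethylsilyl)oxy]-2-methylhex-2-en-4-ynoate
Product: 18 (2Z)-6-[(tert-butyldimethylsilyl)oxy]-2-methylhex-2-en-4-ynoic acid
Conditions: LiOH, THF/EtOH/H2O, 0 to 25 °C; then 1 M HCl (0 °C) to pH 3
Reagents that add atoms: lithium hydroxide, [Li+].[OH-]
Why: Mild saponification of the ethyl ester, which should leave the propargylic silyl ether and the Z geometry intact.

Step 10
Reactants: 18 (2Z)-6-[(tert-butyldimethylsilyl)oxy]-2-methylhex-2-en-4-ynoic acid; 13 (2R,3R)-3-methyl-1-(1,3-oxazol-5-yl)hept-6-yn-2-ol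
Product: 20 (2R,3R)-3-methyl-1-(1,3-oxazol-5-yl)hept-6-yn-2-yl (2Z)-6-[(tert-butyldimethylsilyl)oxy]-2-methylhex-2-en-4-ynoate, via mixed anhydride 19 (not isolated)
Conditions: 2,4,6-trichlorobenzoyl chloride, Et3N, toluene, 25 °C; then 13, DMAP, 25 °C
Reagents that add atoms: none
Why: Yamaguchi esterification through the mixed trichlorobenzoic anhydride acylates the hindered C9′ alcohol with retention at C9′ and avoids the ketene and conjugate-addition pathways that isomerise (Z)-2-methyl enoates.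

Step 11
Reactants: 9 5-{(2R,3S)-2-[(tert-butyldimethylsilyl)oxy]-4-iodo-3-methylbutyl}-1,3-oxazole
Product: 21 (2R,3S)-4-iodo-3-methyl-1-(1,3-oxazol-5-yl)butan-2-ol
Conditions: HF (48% aq.), MeCN, 0 to 25 °C
Reagents that add atoms: none
Why: Acidic fluoride cleavage of the secondary silyl ether, under which the primary iodide is not displaced.

Step 12
Reactants: 21 (2R,3S)-4-iodo-3-methyl-1-(1,3-oxazol-5-yl)butan-2-ol; 22 prop-2-ynoic acid
Product: 23 (2R,3S)-4-iodo-3-methyl-1-(1,3-oxazol-5-yl)butan-2-yl prop-2-ynoate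
Conditions: DCC, DMAP (5 mol%), CH2Cl2, −20 °C
Reagents that add atoms: none
Why: Steglich carbodiimide esterification at low temperature with only catalytic DMAP, which limits amine addition to the propiolate and keeps C9 unchanged.

Step 13
Reactants: 23 (2R,3S)-4-iodo-3-methyl-1-(1,3-oxazol-5-yl)butan-2-yl prop-2-ynoate
Product: 24 (2R,3S)-4-iodo-3-methyl-1-(1,3-oxazol-5-yl)butan-2-yl (2Z)-3-iodoprop-2-enoate
Conditions: NaI, AcOH, 70 °C
Reagents that add atoms: sodium iodide, [Na+].[I-]
Why: Anti-hydroiodination of the propiolate ester should give the (Z)-3-iodoacrylate under kinetic control.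

Step 14
Reactants: 20 (2R,3R)-3-methyl-1-(1,3-oxazol-5-yl)hept-6-yn-2-yl (2Z)-6-[(tert-butyldimethylsilyl)oxy]-2-methylhex-2-en-4-ynoate; 24 (2R,3S)-4-iodo-3-methyl-1-(1,3-oxazol-5-yl)butan-2-yl (2Z)-3-iodoprop-2-enoate
Product: 25 (2R,3S)-4-iodo-3-methyl-1-(1,3-oxazol-5-yl)butan-2-yl (2Z,8R,9R)-9-{[(2Z)-6-[(tert-butyldimethylsilyl)oxy]-2-methylhex-2-en-4-ynoyl]oxy}-8-methyl-10-(1,3-oxazol-5-yl)dec-2-en-4-ynoate
Conditions: Pd(PPh3)2Cl2 (5 mol%), CuI (10 mol%), Et3N, THF (degassed), 0 to 25 °C
Reagents that add atoms: none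
Why: Sonogashira coupling of the terminal alkyne with the vinyl iodide forms C3′–C4′ with retention of the Z geometry, while the primary alkyl iodide and the internal alkyne do not react under these conditions.

Step 15
Reactants: 25 (the silyl ether named in step 14)
Product: 26 (2R,3S)-4-iodo-3-methyl-1-(1,3-oxazol-5-yl)butan-2-yl (2Z,8R,9R)-9-{[(2Z)-6-hydroxy-2-methylhex-2-en-4-ynoyl]oxy}-8-methyl-10-(1,3-oxazol-5-yl)dec-2-en-4-ynoate
Conditions: HF·pyridine, pyridine, THF, 0 °C
Reagents that add atoms: none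
Why: Buffered fluoride desilylation should cleave the primary propargylic silyl ether without touching esters, oxazoles or the alkyl iodide.

Step 16
Reactants: 26 (the propargylic alcohol named in step 15)
Product: 27 (2R,3S)-4-iodo-3-methyl-1-(1,3-oxazol-5-yl)butan-2-yl (2Z,8R,9R)-9-{[(2Z)-6-bromo-2-methylhex-2-en-4-ynoyl]oxy}-8-methyl-10-(1,3-oxazol-5-yl)dec-2-en-4-ynoate
Conditions: CBr4, PPh3, 2,6-lutidine, CH2Cl2, −20 to 0 °C
Reagents that add atoms: carbon tetrabromide, BrC(Br)(Br)Br
Why: Appel bromination converts the propargylic alcohol into the primary bromide by SN2 displacement, which at low temperature should occur without allenic transposition.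

Step 17
Reactants: 27 (the bromo iodide named in step 16)
Product: 28 (3Z,9R,10R,13Z,19R,20R)-3,9,19-trimethyl-10,20-bis(1,3-oxazol-5-ylmethyl)-1,11-dioxacycloicosa-3,13-diene-5,15-diyne-2,12-dione
Conditions: NiBr2·glyme (30 mol%), 2,2′:6′,2″-terpyridine (30 mol%), Mn powder (4 equiv), DMA/THF, 25 °C, addition of 27 over 12 h to 2 mM
Reagents that add atoms: none
Why: Proposed new method: an intramolecular nickel-catalysed reductive cross-electrophile coupling of a primary propargylic bromide (C6) with a primary alkyl iodide (C7), in which low-valent nickel–terpyridine, kept reduced by manganese, turns the iodide into an alkylnickel species, abstracts bromine from the more easily reduced propargylic C6–Br bond, captures the propargylic radical and forms C6–C7 by reductive elimination from trivalent nickel. The closest known reaction types are the intermolecular nickel/terpyridine Negishi coupling of propargylic bromides with alkylzinc halides (used in step 5 for the matching bond C6′–C7′) and nickel-catalysed reductive allyl–alkyl and alkyl–alkyl couplings of two halides; the zinc-free macrocyclic version is new. The 20-membered ring is closed head-to-tail between the two chain ends (formally a 20-exo-tet substitution at C6) and no stereocentre is formed, C8, C9, C8′ and C9′ being spectators. The step needs propargyl over allenyl bonding, which should be secured because C6 is an unhindered primary CH2 whereas C4 is fully substituted and conjugated to the enoate, and it needs ring closure over oligomerisation, which is addressed by slow addition to 2 mM and by the two rigid (Z)-enyne units and s-trans esters that leave few rotatable bonds in the 20-atom chain. Chemoselectivity rests on the two carbon–halogen bonds being the only readily reducible sites, and the Z geometry at C2=C3 and C2′=C3′ should persist because neither alkene takes part.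

Step 18
Reactants: 28 (the macrocyclic bis-enyne named in step 17)
Product: 29 (3Z,5Z,9R,10R,13Z,15Z,19R,20R)-3,9,19-trimethyl-10,20-bis(1,3-oxazol-5-ylmethyl)-1,11-dioxacycloicosa-3,5,13,15-tetraene-2,12-dione (CNP0128396.1)
Conditions: Zn dust pre-activated with Cu(OAc)2 and AgNO3, MeOH/H2O/1,4-dioxane, 40 °C
Reagents that add atoms: none
Why: Boland-type cis-semi-reduction of both conjugated enyne units with copper/silver-activated zinc should deliver the (Z)-alkenes C4=C5 and C4′=C5′ without over-reduction, esters and oxazoles being inert.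

## Compound list

1 | (4R)-4-[(tert-butyldimethylsilyl)oxy]cyclopent-2-en-1-one | C1=C[C@@H](CC1=O)O[Si](C)(C)C(C)(C)C | starting material
2 | tert-butyldimethyl{[(1R,2R)-2-methyl-4-[(trimethylsilyl)oxy]cyclopent-3-en-1-yl]oxy}silane | C=1[C@@H](C)[C@@H](CC=1O[Si](C)(C)C)O[Si](C)(C)C(C)(C)C | intermediate
3 | (3R,4R)-3-[(tert-butyldimethylsilyl)oxy]-5-hydroxy-4-methylpentanoic acid | OC[C@@H](C)[C@@H](CC(=O)O)O[Si](C)(C)C(C)(C)C | intermediate
4 | (4R,5R)-4-[(tert-butyldimethylsilyl)oxy]-5-methyloxan-2-one | C1[C@@H](C)[C@@H](CC(=O)O1)O[Si](C)(C)C(C)(C)C | intermediate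
5 | methyl isocyanide | C[N+]#[C-] | starting material
6 | lithiomethyl isocyanide | [Li]C[N+]#[C-] | intermediate
7 | (4R,5R)-4-[(tert-butyldimethylsilyl)oxy]-6-hydroxy-1-isocyano-5-methylhexan-2-one (formed as its lithium salt) | OC[C@@H](C)[C@@H](CC(=O)C[N+]#[C-])O[Si](C)(C)C(C)(C)C | intermediate
8 | (2R,3R)-3-[(tert-butyldimethylsilyl)oxy]-2-methyl-4-(1,3-oxazol-5-yl)butan-1-ol | OC[C@@H](C)[C@@H](Cc1cnco1)O[Si](C)(C)C(C)(C)C | intermediate
9 | 5-{(2R,3S)-2-[(tert-butyldimethylsilyl)oxy]-4-iodo-3-methylbutyl}-1,3-oxazole | IC[C@@H](C)[C@@H](Cc1cnco1)O[Si](C)(C)C(C)(C)C | intermediate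
10 | 3-bromo-1-(trimethylsilyl)prop-1-yne | C[Si](C)(C)C#CCBr | starting material
11 | {(2S,3R)-3-[(tert-butyldimethylsilyl)oxy]-2-methyl-4-(1,3-oxazol-5-yl)butyl}(iodo)zinc | I[Zn]C[C@@H](C)[C@@H](Cc1cnco1)O[Si](C)(C)C(C)(C)C | intermediate
12 | 5-{(2R,3R)-2-[(tert-butyldimethylsilyl)oxy]-3-methyl-7-(trimethylsilyl)hept-6-yn-1-yl}-1,3-oxazole | C[Si](C)(C)C#CCC[C@@H](C)[C@@H](Cc1cnco1)O[Si](C)(C)C(C)(C)C | intermediate
13 | (2R,3R)-3-methyl-1-(1,3-oxazol-5-yl)hept-6-yn-2-ol | C#CCC[C@@H](C)[C@@H](Cc1cnco1)O | intermediate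
14 | 4-[(tert-butyldimethylsilyl)oxy]but-2-yn-1-ol | OCC#CCO[Si](C)(C)C(C)(C)C | starting material
15 | 4-[(tert-butyldimethylsilyl)oxy]but-2-ynal | O=CC#CCO[Si](C)(C)C(C)(C)C | intermediate
16 | ethyl 2-[bis(2,2,2-trifluoroethoxy)phosphoryl]propanoate | CCOC(=O)C(C)P(=O)(OCC(F)(F)F)OCC(F)(F)F | starting material
17 | ethyl (2Z)-6-[(tert-butyldimethylsilyl)oxy]-2-methylhex-2-en-4-ynoate | CCOC(=O)/C(C)=C\C#CCO[Si](C)(C)C(C)(C)C | intermediate
18 | (2Z)-6-[(tert-butyldimethylsilyl)oxy]-2-methylhex-2-en-4-ynoic acid | OC(=O)/C(C)=C\C#CCO[Si](C)(C)C(C)(C)C | intermediate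
19 | (2Z)-6-[(tert-butyldimethylsilyl)oxy]-2-methylhex-2-en-4-ynoic 2,4,6-trichlorobenzoic anhydride | O=C(OC(=O)/C(C)=C\C#CCO[Si](C)(C)C(C)(C)C)c1c(Cl)cc(Cl)cc1Cl | intermediate
20 | (2R,3R)-3-methyl-1-(1,3-oxazol-5-yl)hept-6-yn-2-yl (2Z)-6-[(tert-butyldimethylsilyl)oxy]-2-methylhex-2-en-4-ynoate | C#CCC[C@@H](C)[C@@H](Cc1cnco1)OC(=O)/C(C)=C\C#CCO[Si](C)(C)C(C)(C)C | intermediate
21 | (2R,3S)-4-iodo-3-methyl-1-(1,3-oxazol-5-yl)butan-2-ol | IC[C@@H](C)[C@@H](Cc1cnco1)O | intermediate
22 | prop-2-ynoic acid | C#CC(=O)O | starting material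
23 | (2R,3S)-4-iodo-3-methyl-1-(1,3-oxazol-5-yl)butan-2-yl prop-2-ynoate | IC[C@@H](C)[C@@H](Cc1cnco1)OC(=O)C#C | intermediate
24 | (2R,3S)-4-iodo-3-methyl-1-(1,3-oxazol-5-yl)butan-2-yl (2Z)-3-iodoprop-2-enoate | IC[C@@H](C)[C@@H](Cc1cnco1)OC(=O)/C=C\I | intermediate
25 | (2R,3S)-4-iodo-3-methyl-1-(1,3-oxazol-5-yl)butan-2-yl (2Z,8R,9R)-9-{[(2Z)-6-[(tert-butyldimethylsilyl)oxy]-2-methylhex-2-en-4-ynoyl]oxy}-8-methyl-10-(1,3-oxazol-5-yl)dec-2-en-4-ynoate | IC[C@@H](C)[C@@H](Cc1cnco1)OC(=O)/C=C\C#CCC[C@@H](C)[C@@H](Cc1cnco1)OC(=O)/C(C)=C\C#CCO[Si](C)(C)C(C)(C)C | intermediate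
26 | (2R,3S)-4-iodo-3-methyl-1-(1,3-oxazol-5-yl)butan-2-yl (2Z,8R,9R)-9-{[(2Z)-6-hydroxy-2-methylhex-2-en-4-ynoyl]oxy}-8-methyl-10-(1,3-oxazol-5-yl)dec-2-en-4-ynoate | IC[C@@H](C)[C@@H](Cc1cnco1)OC(=O)/C=C\C#CCC[C@@H](C)[C@@H](Cc1cnco1)OC(=O)/C(C)=C\C#CCO | intermediate
27 | (2R,3S)-4-iodo-3-methyl-1-(1,3-oxazol-5-yl)butan-2-yl (2Z,8R,9R)-9-{[(2Z)-6-bromo-2-methylhex-2-en-4-ynoyl]oxy}-8-methyl-10-(1,3-oxazol-5-yl)dec-2-en-4-ynoate | IC[C@@H](C)[C@@H](Cc1cnco1)OC(=O)/C=C\C#CCC[C@@H](C)[C@@H](Cc1cnco1)OC(=O)/C(C)=C\C#CCBr | intermediate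
28 | (3Z,9R,10R,13Z,19R,20R)-3,9,19-trimethyl-10,20-bis(1,3-oxazol-5-ylmethyl)-1,11-dioxacycloicosa-3,13-diene-5,15-diyne-2,12-dione | C/C1=C/C#CCC[C@@H](C)[C@@H](Cc2cnco2)OC(=O)/C=C\C#CCC[C@@H](C)[C@@H](Cc2cnco2)OC1=O | intermediate
29 | (3Z,5Z,9R,10R,13Z,15Z,19R,20R)-3,9,19-trimethyl-10,20-bis(1,3-oxazol-5-ylmethyl)-1,11-dioxacycloicosa-3,5,13,15-tetraene-2,12-dione (CNP0128396.1) | C/C1=C/C=C\CC[C@@H](C)[C@@H](Cc2cnco2)OC(=O)/C=C\C=C/CC[C@@H](C)[C@@H](Cc2cnco2)OC1=O | target

## Step count and risks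

Total step count: 18. Longest linear sequence: 12 steps (steps 1–6, 10, 14–18).

Steps most likely to fail:

1. Step 17 (carries the label "Proposed new method:"). Possible failures are bonding at the allenyl terminus C4 instead of C6, hydrodehalogenation of one or both chain ends, chain growth by intermolecular coupling, addition of the C7 radical or of low-valent nickel to an enyne unit, and loss of the Z geometry at C2=C3 through the delocalised propargylic radical. The fallback uses known chemistry: it makes the C6–C7 bond intermolecularly and closes the ring at C3′–C4′. It sets out from 20 and from iodide 9. Compound 20 would be desilylated (HF·pyridine) to (2R,3R)-3-methyl-1-(1,3-oxazol-5-yl)hept-6-yn-2-yl (2Z)-6-hydroxy-2-methylhex-2-en-4-ynoate F1 and brominated (CBr4, PPh3) to the corresponding 6-bromo ester F2. The alkylzinc iodide 11, made from 9 as in step 5, would then be coupled with F2 under the NiCl2·glyme/terpyridine Negishi conditions to give the silyl-protected C6–C7-linked enynoate F3. Aqueous HF would free the C9 alcohol F4, which would be esterified with 22 (DCC) to the propiolate F5 and hydroiodinated (NaI, AcOH) to the (Z)-3-iodoacrylate F6. An intramolecular Sonogashira coupling (Pd(PPh3)4, CuI, Et3N, THF, 1 mM) would then close the 20-membered ring and come back to the route at 28.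

2. Step 10. Possible failures are isomerisation of the (Z)-2-methyl enoate to E during carboxyl activation, lactonisation of the free (Z)-enynoic acid onto its own alkyne, and slow acylation of the hindered secondary alcohol. The fallback builds the Z-enoate on an ester that is already in place; it sets out from 13 (together with 16 and 15) and returns at 20. Compound 16 would be hydrolysed with Me3SnOH (then dilute HCl) to 2-[bis(2,2,2-trifluoroethoxy)phosphoryl]propanoic acid F7, which would acylate 13 (DCC, DMAP) to the phosphonate ester F8. A Still–Gennari olefination of F8 with ynal 15 (KN(SiMe3)2, 18-crown-6, THF, −78 °C) would then give 20.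

3. Step 3. Possible failures are β-elimination of the C9 silyloxy group after ring opening, over-addition to the ketone, and incomplete ring closure of the isocyano ketone. The fallback switches from acylation of an isocyanide anion to a van Leusen condensation; it sets out from lactone 4 and returns at 8. Compound 4 would be reduced with i-Bu2AlH (CH2Cl2, −78 °C) to (4R,5R)-4-[(tert-butyldimethylsilyl)oxy]-5-methyloxan-2-ol F9 (anomeric mixture). Its open hydroxy-aldehyde form would be condensed with p-toluenesulfonylmethyl isocyanide (K2CO3, MeOH, reflux) to give 8 directly.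

Further compounds

F1 | step 17 | (2R,3R)-3-methyl-1-(1,3-oxazol-5-yl)hept-6-yn-2-yl (2Z)-6-hydroxy-2-methylhex-2-en-4-ynoate | C#CCC[C@@H](C)[C@@H](Cc1cnco1)OC(=O)/C(C)=C\C#CCO
F2 | step 17 | (2R,3R)-3-methyl-1-(1,3-oxazol-5-yl)hept-6-yn-2-yl (2Z)-6-bromo-2-methylhex-2-en-4-ynoate | C#CCC[C@@H](C)[C@@H](Cc1cnco1)OC(=O)/C(C)=C\C#CCBr
F3 | step 17 | (2R,3R)-3-methyl-1-(1,3-oxazol-5-yl)hept-6-yn-2-yl (2Z,8R,9R)-9-[(tert-butyldimethylsilyl)oxy]-2,8-dimethyl-10-(1,3-oxazol-5-yl)dec-2-en-4-ynoate | C#CCC[C@@H](C)[C@@H](Cc1cnco1)OC(=O)/C(C)=C\C#CCC[C@@H](C)[C@@H](Cc1cnco1)O[Si](C)(C)C(C)(C)C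
F4 | step 17 | (2R,3R)-3-methyl-1-(1,3-oxazol-5-yl)hept-6-yn-2-yl (2Z,8R,9R)-9-hydroxy-2,8-dimethyl-10-(1,3-oxazol-5-yl)dec-2-en-4-ynoate | C#CCC[C@@H](C)[C@@H](Cc1cnco1)OC(=O)/C(C)=C\C#CCC[C@@H](C)[C@@H](Cc1cnco1)O
F5 | step 17 | (2R,3R)-3-methyl-1-(1,3-oxazol-5-yl)hept-6-yn-2-yl (2Z,8R,9R)-2,8-dimethyl-10-(1,3-oxazol-5-yl)-9-(prop-2-ynoyloxy)dec-2-en-4-ynoate | C#CCC[C@@H](C)[C@@H](Cc1cnco1)OC(=O)/C(C)=C\C#CCC[C@@H](C)[C@@H](Cc1cnco1)OC(=O)C#C
F6 | step 17 | (2R,3R)-3-methyl-1-(1,3-oxazol-5-yl)hept-6-yn-2-yl (2Z,8R,9R)-9-{[(2Z)-3-iodoprop-2-enoyl]oxy}-2,8-dimethyl-10-(1,3-oxazol-5-yl)dec-2-en-4-ynoate | C#CCC[C@@H](C)[C@@H](Cc1cnco1)OC(=O)/C(C)=C\C#CCC[C@@H](C)[C@@H](Cc1cnco1)OC(=O)/C=C\I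
F7 | step 10 | 2-[bis(2,2,2-trifluoroethoxy)phosphoryl]propanoic acid | OC(=O)C(C)P(=O)(OCC(F)(F)F)OCC(F)(F)F
F8 | step 10 | (2R,3R)-3-methyl-1-(1,3-oxazol-5-yl)hept-6-yn-2-yl 2-[bis(2,2,2-trifluoroethoxy)phosphoryl]propanoate (both epimers at the phosphonate carbon) | C#CCC[C@@H](C)[C@@H](Cc1cnco1)OC(=O)C(C)P(=O)(OCC(F)(F)F)OCC(F)(F)F
F9 | step 3 | (4R,5R)-4-[(tert-butyldimethylsilyl)oxy]-5-methyloxan-2-ol (anomeric mixture) | C1[C@@H](C)[C@@H](CC(O)O1)O[Si](C)(C)C(C)(C)C
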